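48% of the substrate still stood in Wednesday's flask at 20.0 h, with product readings flat at 51% since 15.0 h, and this is the flask asked about.

the same everywhere: substrate 1.8 M; free catalyst 0.72 mol%

|  | capture agent | temperature | remark | time |
|---|---|---|---|---|
| Wednesday's | 0.036 M | 35 °C | the very flask that is asked about, followed so far |  |
| Thursday's | 0.036 M | 30 °C | run made earlier |  |
| flask | 0.0360 M | 35 °C |  | 30 h |

| run | time / h | product / % | substrate / % |
|---|---|---|---|
| Wednesday's | 1.33 | 12 | 88 |
| Wednesday's | 4.00 | 26 | 75 |
| Wednesday's | 6.00 | 31 | 67 |
| Wednesday's | 10.0 | 40 | 57 |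
| Wednesday's | 15.0 | 51 | 53 |
| Wednesday's | 20.0 | 51 | 48 |
| Thursday's | 1.33 | 4 | 95 |
| Thursday's | 4.00 | 17 | 83 |
| Thursday's | 6.00 | 22 | 77 |
| Thursday's | 10.0 | 32 | 69 |
| Thursday's | 15.0 | 36 | 63 |
| Thursday's | 20.0 | 36 | 61 |

(each reading ± 1.5 percentage points)

- west: change nothing and wait 30 h more
- north-west: at 30 h add free catalyst, 50.0% of the amount charged, then wait 30 h
- south-west: at 30 h raise the temperature by 25 K, then wait 30 h
- east: at 30 h take out 90% of the product then present, then wait 30 h

- product taken out counts as made
- additions bring no volume worth counting

- product, in percent of the substrate first charged, at 30 h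
- the option that brings most further product ("none" if no option brings more than 2 percentage points) (west / north-west / south-west / east / none)
- product present, with what was taken out counted in, in percent of the substrate first charged, after south-west
- product present, with what was taken out counted in, in percent of the substrate first charged, after east

I read that stop as a catalyst wearing out, so I needed two times. The substrate time is the pseudo-first-order time of the substrate under fresh catalyst, and Wednesday's first reading gives 10.4 h, with that reading's scatter in it. The catalyst life is the time in which the activity falls by the same factor. Logarithms join them: the logarithm of c(substrate) at the start over c(substrate) at the stop counts the substrate times the catalyst worked. So this 0.734 is the life ratio, catalyst life over substrate time, which makes the life 7.64 h.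

As a test I took the reading at 6.00 h, which had used 54.6% of the ratio, while a life of that length predicts 54.4%. By 30 h, which is 3.93 lives, I reckoned 1.97% of the activity left and product near 52.0%. West then adds 0.69 percentage points, and I put east at the same gain. North-west brings fresh catalyst worth 0.367 of ratio, which on the remaining substrate gives 15 points, more than west, so north-west was my choice.

The forecast, which held that “the catalyst dies at a similar rate at both temperatures”, gave 54%, above my figure, chose north-west, and put south-west at 61% and east at 55%.

The flask gave 52.7%, and north-west brought 19 points against my 15 points, with south-west ending at 55.6% and east at 55.0%. At 30.0 h, 90.7% of the catalyst charged lay as trapped intermediate and 2.20% as free catalyst.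

    substrate + free catalyst ⇌ catalyst intermediate A (K = 0.359 M⁻¹, k = 27.6 M⁻¹ h⁻¹, Ea = 71.0 kJ mol⁻¹, ΔH = −29.0 kJ mol⁻¹)
    catalyst intermediate A ⇌ catalyst intermediate B (K = 2.23, k = 307 h⁻¹, Ea = 74.0 kJ mol⁻¹, ΔH = 30.0 kJ mol⁻¹)
    catalyst intermediate B ⇌ free catalyst + product (K = 7.45 M, k = 51.0 h⁻¹, Ea = 84.0 kJ mol⁻¹, ΔH = −20.0 kJ mol⁻¹)
    product + catalyst intermediate B → spent catalyst (k = 0.0660 M⁻¹ h⁻¹, Ea = 63.0 kJ mol⁻¹)
    catalyst intermediate A + capture agent → trapped intermediate (k = 29.6 M⁻¹ h⁻¹, Ea = 59.0 kJ mol⁻¹)
    (constants at 35 °C)

The product that the ratio reckons for the stop, 52.0%, stands beside 54.3% for this flask at 300 h. In a neighbour flask, with 0.29 mol% of free catalyst and the other charges as before, I held the life and stretched the substrate time, so the ratio becomes 0.296 and product 25.6%; that flask gave 22.5%.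

The readings were generated by integration for an exercise.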